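In a one-step first-order world a substrate loses the same fraction of itself each minute, so its rate of loss shrinks in step with what remains. The runs below are tested against that picture.

| setting | alpha | delta | noon | winter |
|---|---|---|---|---|
| J | 0.87 M | 2 M | 1.3 M | 1.3 M |
| L | 45 mM (held) | 45 mM (held) | 45 mM (held) | 45 mM (held) |
| remark | run made earlier | run made earlier |  |  |
| time |  |  | 10 min | 4.0 min |

| run | time / min | X / % | Q / % | E / % | J / % |
|---|---|---|---|---|---|
| alpha | 0.833 | 7.8 | 1.2 | 8.9 | 82.7 |
| alpha | 1.50 | 12.6 | 1.7 | 14.9 | 70.9 |
| alpha | 2.50 | 19.2 | 3.0 | 22.2 | 55.7 |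
| alpha | 3.00 | 21.8 | 4.4 | 24.6 | 48.7 |
| alpha | 4.00 | 26.2 | 6.2 | 29.9 | 38.3 |
| alpha | 5.00 | 30.1 | 7.1 | 33.7 | 30.7 |
| delta | 0.833 | 6.7 | 0.7 | 7.9 | 84.4 |
| delta | 1.50 | 10.4 | 2.9 | 15.1 | 73.0 |
| delta | 2.50 | 15.7 | 5.6 | 21.9 | 57.1 |
| delta | 3.00 | 16.9 | 7.1 | 25.8 | 51.7 |
| delta | 4.00 | 20.6 | 11.6 | 29.8 | 39.6 |
| delta | 5.00 | 23.4 | 12.5 | 34.4 | 29.8 |

(readings scatter by 0.5 percentage points)

- in percentages every species weighs as the J in it: one Q counts as two
- at the start none of L is in solution

* which of these there is most of at the end, counted by the J in it, noon (Q / J / X / E)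
* which of these there is most of at the end, counted by the J in it, winter (Q / J / X / E)
* final amount of the leader among these, as a percentage of the J charged, in noon
* final amount of the leader among these, as a percentage of the J charged, in winter

The last alpha reading gives a fractional rate of loss of J of 0.236 /min. The delta run, with about twice the charge, gives 0.242 /min, much the same, so the reckoning here uses the alpha figure for noon and winter, whose charge lies between the two. At its last reading, the alpha run puts the share of the lost J that appears as E, its selectivity, at 0.486; the delta run gives 0.490.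

Read as a one-step decay, the rate of loss in winter has fallen by 4.0 min to 38.9 % of its starting value, and in noon by 10 min to 9.42 %. These factors are also the J remaining. The accumulated E is the share times what has gone: 29.7 % in winter and 44.0 % in noon. The slowing brings falling J level with rising E at 4.73 min, the crossing time. Winter is read earlier, so J should lead there. Noon is read later, so E should lead, since X stands below E at the last alpha reading.

The forecast names E for noon at 44.5 %, between 42.5 % and 46.5 %, and J for winter at 38.7 %, between 37.2 % and 40.2 %, holding that “J splits roughly evenly into E and X”.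

The flask gives E at 43.0 % in noon and J at 38.5 % in winter.

    L ⇌ Z, rate k1*(csat - [Z]) (kL = 0.210 /s)
    J + Z → X (k = 0.0500 /M/s)
    J → E (k = 0.00190 /s)
    2 Z → D (k = 0.0770 /M/s)
    J + X → Q (k = 0.00150 /M/s)
    X → G (k = 2.10 × 10⁻⁶ /s)

The difference in time is the main reason the two flasks part: with that difference taken away, noon read at winter's time, its E stands at 29.9 % instead of 43.0 %. In the flask J and E level at 4.64 min, against the 4.73 min reckoned, so winter, read at 4.0 min, stands 0.644 min short of the flask's own crossing. A neighbour of noon, the same flask read at 6.0 min, lies past the crossing, and the reckoning gives it E at 36.8 % and J at 24.3 %. That flask holds E at 36.7 % and J at 23 %.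

The numbers in the tables were generated by integration for an exercise.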